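The protic impurity in this flask is charged far below the starting material, at 0.580 mM against 0.029 M, so I treated the run as a pool of interconverting isomers with one small correction, and I computed that correction on its own.

starting material 0.029 M; protic impurity 0.580 mM; time 15 min

    starting material ⇌ target (K1 = 1.7, k1 = 0.10 s⁻¹)
    target ⇌ isomer of the product A (K2 = 0.79, k2 = 0.14 s⁻¹)
    starting material + protic impurity → quenched substrate (k3 = 35 M⁻¹ s⁻¹)
    target ⇌ isomer of the product B (K4 = 0.96, k4 = 0.046 s⁻¹)

- the reaction counts as stopped when no species that holds the starting material changes by six tenths of a point or more over the second half of the time
- run time (flask): 15 min

1. which holds at 15 min: what has brought the reaction to rest, or that it has not come to rest (forward and back rates have come level / all of the starting material has reacted / it is still moving)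
2. share of the starting material used up at 15 min
3. target at 15 min, in percent of the starting material charged
4. isomer of the product B at 15 min, in percent of the starting material charged

I called the correction the loss share: the charge of protic impurity as a fraction of the charge of starting material, 2.00%. Step 3 takes one starting material for each impurity and gives nothing back, so I expected this fraction of the charge to leave the pool, with the impurity as the limiting reagent of that step.

In the first instants, I reckoned, the starting material went forward to target 4.9 times as fast as it went to quenched substrate, while the impurity, facing the full charge, had a half-life of 0.0114 min.

In the middle, the reversible steps took over. Step 1 has a forward half-life of 0.12 min, step 2 has one of 0.0825 min, and step 4 relaxes with a half-life of 0.123 min. All of these are short against 15 min, so I expected forward and back rates to come level well before the end.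

Level steps weigh starting material, target, isomer of the product A and isomer of the product B as 1 to 1.7 to 1.34 to 1.63, a sum of 5.67. With the starting material at its share of the pool, 17.3% of the charge, I reckoned the impurity's half-life at 0.0659 min, still short against 15 min, so I counted its whole charge as reacted.

At the end, then, the remaining 98.0% of the charge split by those weights. That gave me 82.7% used up, target at 29.4% and isomer of the product B at 28.2%. In this reckoning the correction itself took 0.58 percentage points from the isomer of the product B.

The forecast, made by someone who saw the problem and nothing further, read: forward and back rates have come level, with 82.7% used up, target 29.4% and isomer of the product B 28.2%, since in its words “the network has long since equilibrated”.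

The simulation gave for this flask, at 15 min: forward and back rates have come level, with 82.7% used up, target 29.4% and isomer of the product B 28.2%. Quenched substrate in this flask stood at 2.00%, with 0% of the impurity's own charge left, against my loss share of 2.00%. A second flask, charged with 9.9 × 10⁻⁴ M of protic impurity and otherwise the same, has a loss share of 3.41%, which puts 27.8% in the isomer of the product B. At 15.0 min that second flask held quenched substrate at 3.41% and isomer of the product B at 27.8%.

The numbers were drawn at random within sensible limits; no experiment stands behind them.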